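Ring A = the six-membered β-triketone (filicinic acid) ring; going round it, its carbons are called the carbonyl carbon (C=O between bridge carbon and acyl carbon), the bridge carbon (bears the CH2 link), the bridge-side enol carbon (C–OH), the quaternary carbon (CMe2), the acyl-side enol carbon (C–OH) and the acyl carbon (bears propanoyl); ring B = benzene ring, ring C = pyran ring.
Endgame: the CH2–aryl bond is cut last (position 6 of chromene 23 adds to the exocyclic methylene trione 24 released from methoxymethyl trione 19); before it come two enol ether hydrolyses and one carbinol oxidation.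
Key disconnection: the carbonyl carbon–bridge carbon bond and the acyl-side enol carbon–acyl carbon bond together; ring A = cyclobutenone 7 (bridge carbon, bridge-side enol carbon, quaternary carbon, acyl-side enol carbon) + methoxyalkyne 12 (acyl carbon, carbonyl carbon) by a vinylketene [2+2]/4π/6π cascade, and 7 = dimethylketene + ethoxyalkyne 4.
Enabling feature: ring A has oxygen on every second carbon (the carbonyl carbon and both enol carbons) and a quaternary carbon between the two enol carbons, the imprint of one ketene C=O and two ynol ether C–O units; the quaternary carbon cannot aromatize, so the cascade stops at the dienone oxidation level the target needs.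
Ring order: four-membered ring (temporary), then ring A; ring C is built on ring B separately (Knoevenagel/oxa-6π); the two halves are joined in the last step.

Key step: step 5

Remark: ring A is a tautomeric β-triketone, so keto/enol tautomers of 19, 24 and 25 are treated as one compound each; the target has no stereocenter, so none has to be controlled.

Step 1
Reactants: 1 ethoxyacetylene, 2 chloromethyl methyl ether
Product: 4 ynol ether 1-ethoxy-3-methoxyprop-1-yne, via lithium ethoxyacetylide 3 (not isolated)
Conditions: n-BuLi, THF, −78 °C; then 2, −78 to 0 °C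
Reagents that add atoms: none
Why: Deprotonation of the terminal ynol ether gives acetylide 3, which is C-alkylated by the very reactive α-chloro ether (alkylation of a lithium acetylide); no stereocenter is formed.

Step 2
Reactants: 4 1-ethoxy-3-methoxyprop-1-yne, 5 isobutyryl chloride
Product: 7 cyclobutenone 3-ethoxy-2-(methoxymethyl)-4,4-dimethylcyclobut-2-en-1-one, via dimethylketene 6 (not isolated)
Conditions: Et3N, CH2Cl2, 40 °C, slow addition of 5
Reagents that add atoms: none
Why: Dehydrochlorination of 5 gives dimethylketene, which undergoes the classical regiospecific ketene–alkoxyalkyne [2+2] cycloaddition (ketene carbonyl carbon to the nucleophilic carbon β to OEt) to give the 3-alkoxycyclobutenone; no stereocenter is formed.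

Step 3
Reactants: 8 2-chloro-1,1-dimethoxyethane, 9 propanal
Product: 11 racemic 1-methoxypent-1-yn-3-ol, via lithium methoxyacetylide 10 (not isolated)
Conditions: LiNEt2 (3 equiv, made from Et2NH and n-BuLi), THF, 0 °C; then 9, −78 °C; then H2O
Reagents that add atoms: none
Why: Twofold elimination (HCl, MeOH) from the chloroacetal and deprotonation give acetylide 10, which adds 1,2 to the aldehyde; the carbinol center forms as the racemate and is erased in step 7, and the methyl ynol ether is chosen because it cannot lose an alkene by a retro-ene reaction at the temperature of step 5.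

Step 4
Reactants: 11 racemic 1-methoxypent-1-yn-3-ol
Product: 12 racemic silyl ether tert-butyl[(1-methoxypent-1-yn-3-yl)oxy]dimethylsilane
Conditions: TBSCl, imidazole, DMF, rt
Reagents that add atoms: tert-butyldimethylsilyl chloride, CC(C)(C)[Si](C)(C)Cl
Why: Standard silylation of a secondary alcohol under basic conditions that the acid-sensitive ynol ether tolerates; the hydroxyl must be masked because it would add to the ketenes of step 5.

Step 5
Reactants: 7 3-ethoxy-2-(methoxymethyl)-4,4-dimethylcyclobut-2-en-1-one, 12 tert-butyl[(1-methoxypent-1-yn-3-yl)oxy]dimethylsilane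
Product: 16 racemic dienone 2-[1-(tert-butyldimethylsilyloxy)propyl]-5-ethoxy-3-methoxy-4-(methoxymethyl)-6,6-dimethylcyclohexa-2,4-dien-1-one, via vinylketene 13 (not isolated), via vinylcyclobutenone 14 (not isolated), via dienylketene 15 (not isolated)
Conditions: 12 (2 equiv), toluene (1 M), 120 °C, sealed tube, argon
Reagents that add atoms: none
Why: Proposed new method: thermal 4π-electrocyclic opening of 7 gives vinylketene 13, whose ketene C=C undergoes [2+2] cycloaddition with ynol ether 12 (ketene carbonyl carbon to the carbon β to OMe makes the bond between the acyl-side enol carbon and the acyl carbon of ring A, ketene α-carbon to the OMe-bearing carbon makes the bond between the bridge carbon and the ring carbonyl carbon), the resulting 4-vinylcyclobutenone 14 opens (4π) to dienylketene 15, and 15 closes to ring A, so that in net terms the two alkyne carbons are inserted between the carbonyl carbon and the α-carbon of 7. The closest known reaction type is the Danheiser benzannulation of cyclobutenones with alkoxy- and siloxyalkynes; the extension proposed here is a 3-alkoxy-4,4-dimethylcyclobutenone with a fully substituted vinylketene, whose cascade must end at the non-aromatizable 6,6-dimethylcyclohexa-2,4-dienone. Ring A is closed by thermal disrotatory 6π-electrocyclization of the (3E)-dienylketene, which re-forms the bond between the quaternary carbon and the acyl-side enol carbon that was broken in the first opening; the other geometric isomer of 15 can only revert to 14, so the reversible ring opening should funnel material to 16. No new stereocenter is created in ring A: the quaternary center of 14 is destroyed again, and the silyloxy-bearing center of 12 is carried through as the racemate. The step needs regioselectivity in the [2+2] event, secured by the polarization of the ynol ether, and it needs bimolecular capture of 13 to outrun its [1,5]-hydrogen shift and dimerization, secured by excess 12 at high concentration.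

Step 6
Reactants: 16 racemic silyl ether dienone
Product: 17 racemic alcohol 5-ethoxy-2-(1-hydroxypropyl)-3-methoxy-4-(methoxymethyl)-6,6-dimethylcyclohexa-2,4-dien-1-one
Conditions: Bu4NF, THF, 0 °C
Reagents that add atoms: none
Why: Fluoride-induced cleavage of the secondary silyl ether (Si–F bond formation); the dienone has no acidic hydrogen (the ring carbon between the carbonyl and the ethoxy-bearing carbon is quaternary) and its vinylogous esters should be inert to basic fluoride at 0 °C.

Step 7
Reactants: 17 racemic alcohol
Product: 18 ketone 5-ethoxy-3-methoxy-4-(methoxymethyl)-6,6-dimethyl-2-propanoylcyclohexa-2,4-dien-1-one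
Conditions: Dess-Martin periodinane, CH2Cl2, 0 °C to rt
Reagents that add atoms: none
Why: Dess-Martin oxidation of a secondary allylic alcohol to the ketone under near-neutral conditions that spare the enol ethers; it installs the propanoyl group and removes the only stereocenter of the route.

Step 8
Reactants: 18 ketone 5-ethoxy-3-methoxy-4-(methoxymethyl)-6,6-dimethyl-2-propanoylcyclohexa-2,4-dien-1-one
Product: 19 trione 3,5-dihydroxy-2-(methoxymethyl)-4,4-dimethyl-6-propanoylcyclohexa-2,5-dien-1-one
Conditions: 1 M aq. HCl, MeOH, rt
Reagents that add atoms: water, O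
Why: Acid-catalysed hydrolysis of two vinylogous esters (first the methoxy group β to two carbonyls, then the ethoxy group of the enolized triketone); the methoxymethyl group should survive because enolate-driven elimination is suppressed at low pH and any ionized CH2 is recaptured by the methanol solvent.

Step 9
Reactants: 20 flopropione 1-(2,4,6-trihydroxyphenyl)propan-1-one, 21 prenal 3-methylbut-2-enal
Product: 23 chromene 1-(5,7-dihydroxy-2,2-dimethyl-2H-chromen-8-yl)propan-1-one, via dienone 22 (not isolated)
Conditions: ethylenediammonium diacetate (10 mol%), 21 (1.0 equiv), toluene, 110 °C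
Reagents that add atoms: none
Why: Amine-salt-catalysed Knoevenagel-type condensation at a free ring carbon gives dienone 22, which closes by oxa-6π-electrocyclization; closure through the oxygen next to the acyl-bearing carbon gives 23, the 6-acyl isomer from the other oxygen is the expected by-product to be separated by chromatography, and the new sp3 carbon carries two methyl groups, so no stereocenter arises.

Step 10
Reactants: 19 trione 3,5-dihydroxy-2-(methoxymethyl)-4,4-dimethyl-6-propanoylcyclohexa-2,5-dien-1-one, 23 chromene 1-(5,7-dihydroxy-2,2-dimethyl-2H-chromen-8-yl)propan-1-one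
Product: 25 target 2-[(5,7-dihydroxy-2,2-dimethyl-8-propanoyl-2H-chromen-6-yl)methyl]-3,5-dihydroxy-4,4-dimethyl-6-propanoylcyclohexa-2,5-dien-1-one, via methylene trione 24 (not isolated)
Conditions: NaOAc, MeOH, 50 °C
Reagents that add atoms: none
Why: Mild base promotes loss of methanol from 19 to the exocyclic methylene trione 24 (an analog of an ortho-quinone methide), to which position 6 of 23, the only free aromatic carbon and flanked by two hydroxyls, adds in a Michael reaction of the kind that underlies formaldehyde and Mannich-base couplings of acylphloroglucinols; in methanol 24 is reversibly recaptured as 19, which should limit self-condensation, and no stereocenter is formed.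

Compound list
1 | ethoxyacetylene (ethoxyethyne) | CCOC#C | starting material
2 | chloromethyl methyl ether | COCCl | starting material
3 | lithium ethoxyacetylide | [Li]C#COCC | intermediate
4 | 1-ethoxy-3-methoxyprop-1-yne | CCOC#CCOC | intermediate
5 | isobutyryl chloride (2-methylpropanoyl chloride) | CC(C)C(Cl)=O | starting material
6 | dimethylketene (2-methylprop-1-en-1-one) | CC(C)=C=O | intermediate
7 | 3-ethoxy-2-(methoxymethyl)-4,4-dimethylcyclobut-2-en-1-one | CCOC1=C(COC)C(=O)C1(C)C | intermediate
8 | 2-chloro-1,1-dimethoxyethane (chloroacetaldehyde dimethyl acetal) | COC(CCl)OC | starting material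
9 | propanal | CCC=O | starting material
10 | lithium methoxyacetylide | [Li]C#COC | intermediate
11 | 1-methoxypent-1-yn-3-ol, racemic | CCC(O)C#COC | intermediate
12 | tert-butyl[(1-methoxypent-1-yn-3-yl)oxy]dimethylsilane, racemic | CCC(C#COC)O[Si](C)(C)C(C)(C)C | intermediate
13 | vinylketene 3-ethoxy-2-(methoxymethyl)-4-methylpenta-1,3-dien-1-one | CCOC(=C(C)C)C(COC)=C=O | intermediate
14 | 2-[1-(tert-butyldimethylsilyloxy)propyl]-4-(1-ethoxy-2-methylprop-1-en-1-yl)-3-methoxy-4-(methoxymethyl)cyclobut-2-en-1-one, racemic mixture of diastereomers | CCOC(=C(C)C)C1(COC)C(OC)=C(C(CC)O[Si](C)(C)C(C)(C)C)C1=O | intermediate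
15 | (3E)-2-[1-(tert-butyldimethylsilyloxy)propyl]-5-ethoxy-3-methoxy-4-(methoxymethyl)-6-methylhepta-1,3,5-trien-1-one, racemic | O=C=C(C(CC)O[Si](C)(C)C(C)(C)C)/C(OC)=C(COC)\C(OCC)=C(C)C | intermediate
16 | 2-[1-(tert-butyldimethylsilyloxy)propyl]-5-ethoxy-3-methoxy-4-(methoxymethyl)-6,6-dimethylcyclohexa-2,4-dien-1-one, racemic | CCOC1=C(COC)C(OC)=C(C(CC)O[Si](C)(C)C(C)(C)C)C(=O)C1(C)C | intermediate
17 | 5-ethoxy-2-(1-hydroxypropyl)-3-methoxy-4-(methoxymethyl)-6,6-dimethylcyclohexa-2,4-dien-1-one, racemic | CCOC1=C(COC)C(OC)=C(C(O)CC)C(=O)C1(C)C | intermediate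
18 | 5-ethoxy-3-methoxy-4-(methoxymethyl)-6,6-dimethyl-2-propanoylcyclohexa-2,4-dien-1-one | CCOC1=C(COC)C(OC)=C(C(=O)CC)C(=O)C1(C)C | intermediate
19 | 3,5-dihydroxy-2-(methoxymethyl)-4,4-dimethyl-6-propanoylcyclohexa-2,5-dien-1-one | CCC(=O)C1=C(O)C(C)(C)C(O)=C(COC)C1=O | intermediate
20 | flopropione, 1-(2,4,6-trihydroxyphenyl)propan-1-one | CCC(=O)c1c(O)cc(O)cc1O | starting material
21 | prenal, 3-methylbut-2-enal | CC(C)=CC=O | starting material
22 | 3,5-dihydroxy-6-(3-methylbut-2-en-1-ylidene)-2-propanoylcyclohexa-2,4-dien-1-one, exocyclic double bond geometry not defined | CCC(=O)C1=C(O)C=C(O)C(=CC=C(C)C)C1=O | intermediate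
23 | 1-(5,7-dihydroxy-2,2-dimethyl-2H-chromen-8-yl)propan-1-one | CCC(=O)c1c(O)cc(O)c2C=CC(C)(C)Oc12 | intermediate
24 | 5-hydroxy-4,4-dimethyl-2-methylidene-6-propanoylcyclohex-5-ene-1,3-dione | CCC(=O)C1=C(O)C(C)(C)C(=O)C(=C)C1=O | intermediate
25 | 2-[(5,7-dihydroxy-2,2-dimethyl-8-propanoyl-2H-chromen-6-yl)methyl]-3,5-dihydroxy-4,4-dimethyl-6-propanoylcyclohexa-2,5-dien-1-one (CNP0277188.0) | CCC(=O)C1=C(O)C(C)(C)C(O)=C(Cc2c(O)c3c(c(C(=O)CC)c2O)OC(C)(C)C=C3)C1=O | target

Total step count: 10. Longest linear sequence: 7 steps (steps 3, 4, 5, 6, 7, 8, 10; equally steps 1, 2, 5, 6, 7, 8, 10).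

Steps most likely to fail

1. Step 5 (Proposed new method). What may go wrong: the alkoxy-stabilized cyclobutenones open sluggishly, and the fully substituted vinylketene is consumed by an intramolecular [1,5]-hydrogen shift from its cis methyl group or by dimerization before the ynol ether captures it. Fallback with known chemistry: it sets out from flopropione 20. Twofold C-methylation (MeI, NaOMe, MeOH) gives 3,5-dihydroxy-4,4-dimethyl-2-propanoylcyclohexa-2,5-dien-1-one F1. A Mannich reaction of F1 with Eschenmoser's salt gives 2-[(dimethylamino)methyl]-3,5-dihydroxy-4,4-dimethyl-6-propanoylcyclohexa-2,5-dien-1-one F2. Warming F2 with chromene 23 eliminates dimethylamine, and the fallback rejoins the route at methylene trione 24, which is taken on to 25 as in step 10.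

2. Step 8. What may go wrong: premature loss of methanol from the methoxymethyl group (a vinylogous acetal before hydrolysis, an enol-activated ether after it), followed by hydration or self-condensation of the methylene trione, or stalling after the first hydrolysis. Fallback with the order of events reversed: it sets out from 18. Catalytic BF3·OEt2 in CH2Cl2 at −40 °C ionizes the methoxymethyl group to the ethoxy-stabilized cation, which alkylates position 6 of chromene 23 (Friedel–Crafts) to give 4-[(5,7-dihydroxy-2,2-dimethyl-8-propanoyl-2H-chromen-6-yl)methyl]-5-ethoxy-3-methoxy-6,6-dimethyl-2-propanoylcyclohexa-2,4-dien-1-one F3. Hydrolysis of the two enol ethers of F3 (aq. HCl, THF) returns to the route at 25.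

3. Step 9. What may go wrong: poor regiocontrol in the pyran ring closure (closure through the oxygen para to the acyl group gives the 6-acyl chromene) and a second condensation to a bis-chromene. Fallback with a blocking group: it sets out from 20. Selective protection of the non-chelated para hydroxyl (MOMCl, i-Pr2NEt, CH2Cl2, 0 °C) gives 1-[2,6-dihydroxy-4-(methoxymethoxy)phenyl]propan-1-one F4. Condensation of F4 with prenal 21 (ethylenediammonium diacetate, toluene, 110 °C) can then close only through an oxygen next to the acyl group and gives 1-[7-hydroxy-5-(methoxymethoxy)-2,2-dimethyl-2H-chromen-8-yl]propan-1-one F5. Acetal cleavage (HCl, MeOH, 40 °C) returns to the route at 23.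

Further compounds
F1 | step 5 | 3,5-dihydroxy-4,4-dimethyl-2-propanoylcyclohexa-2,5-dien-1-one | CCC(=O)C1=C(O)C(C)(C)C(O)=CC1=O
F2 | step 5 | 2-[(dimethylamino)methyl]-3,5-dihydroxy-4,4-dimethyl-6-propanoylcyclohexa-2,5-dien-1-one | CCC(=O)C1=C(O)C(C)(C)C(O)=C(CN(C)C)C1=O
F3 | step 8 | 4-[(5,7-dihydroxy-2,2-dimethyl-8-propanoyl-2H-chromen-6-yl)methyl]-5-ethoxy-3-methoxy-6,6-dimethyl-2-propanoylcyclohexa-2,4-dien-1-one | CCOC1=C(Cc2c(O)c3c(c(C(=O)CC)c2O)OC(C)(C)C=C3)C(OC)=C(C(=O)CC)C(=O)C1(C)C
F4 | step 9 | 1-[2,6-dihydroxy-4-(methoxymethoxy)phenyl]propan-1-one | CCC(=O)c1c(O)cc(OCOC)cc1O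
F5 | step 9 | 1-[7-hydroxy-5-(methoxymethoxy)-2,2-dimethyl-2H-chromen-8-yl]propan-1-one | CCC(=O)c1c(O)cc(OCOC)c2C=CC(C)(C)Oc12
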